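**Retrosynthetic overview**
- Target ⇐ bis-silyl ether by fluoride desilylation; the 4-hydroxyphenyl ring is carried in from 4-(2-bromoethyl)phenol.
- Ring A (central arene) and ring B (pyran) ⇐ one thermal cascade from a vinylketene and a siloxyalkyne: [2+2], 4π opening, 6π closure (ring A first), then loss of MeOH to an ortho-quinone methide and oxa-6π closure (ring B second).
- Vinylketene ⇐ β,γ-unsaturated acid that already carries the prenyl and arylethyl groups ⇐ arylethyl Grignard + diketene, then α-prenylation.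
- Siloxyalkyne ⇐ prenal + acetylene (addition, O-methylation), then acetylide oxidation and O-silylation; it supplies C4a, C5–O and C2–C4.
- The ketene oxygen becomes O1 and the alkyne oxygen becomes the C5 hydroxyl, so the direction of pyran closure is fixed by construction.

Assumption: the target has no stereocentre and no stereogenic double bond, so "single enantiomer" is taken to mean the one achiral compound; racemic centres in intermediates are erased in step 6.
Assumption: metal salts that are only protonated on aqueous work-up are not numbered separately.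

Step 1
Reactants: 1 4-(2-bromoethyl)phenol
Product: 2 [4-(2-bromoethyl)phenoxy]tri(propan-2-yl)silane
Conditions: TIPSCl, imidazole, CH2Cl2, 0 °C to rt
Reagents that add atoms: chlorotri(propan-2-yl)silane (TIPSCl), CC(C)[Si](Cl)(C(C)C)C(C)C
Why: Imidazole-promoted O-silylation of the phenol (silyl ether formation) masks the acidic OH for the organometallic and ketene steps; no stereocentre is involved.

Step 2
Reactants: 2 [4-(2-bromoethyl)phenoxy]tri(propan-2-yl)silane; 3 diketene (4-methylideneoxetan-2-one)
Product: 5 3-methylidene-5-{4-[(triisopropylsilyl)oxy]phenyl}pentanoic acid, via arylethylmagnesium bromide 4 (not isolated)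
Conditions: Mg, THF, rt; then 3, NiCl2 (5 mol %), THF, 0 °C to rt; 1 M HCl
Reagents that add atoms: none
Why: Under nickel catalysis the primary alkyl Grignard reagent couples at the vinylic C–O bond of diketene (Kumada-type cross-coupling with opening of the enol lactone), which gives the 3-methylidene acid with the alkene fixed in the β,γ-position; no stereocentre is formed.

Step 3
Reactants: 5 3-methylidene-5-{4-[(triisopropylsilyl)oxy]phenyl}pentanoic acid; 6 1-bromo-3-methylbut-2-ene (prenyl bromide)
Product: 8 racemic 5-methyl-2-(4-{4-[(triisopropylsilyl)oxy]phenyl}but-1-en-2-yl)hex-4-enoic acid, via dilithium dienediolate 7 (not isolated)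
Conditions: LiN(i-Pr)2 (2.2 equiv), THF, −78 to 0 °C; 6, −78 °C to rt; 1 M HCl
Reagents that add atoms: none
Why: The carboxylic acid dianion is alkylated by the allylic bromide at the α-carbon (kinetic α-alkylation of a lithium dienediolate, the lavandulic acid pattern), so the 1,1-disubstituted alkene stays out of conjugation; the new α-stereocentre is racemic and is erased in step 6.

Step 4
Reactants: 9 acetylene; 10 3-methylbut-2-enal (prenal)
Product: 13 racemic 3-methoxy-5-methylhex-4-en-1-yne, via lithium acetylide 11 (not isolated), via lithium alkoxide 12 (not isolated)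
Conditions: n-BuLi, THF, −78 °C; 10, −78 to 0 °C; then MeI, DMSO, 0 °C to rt
Reagents that add atoms: iodomethane (MeI), CI
Why: 1,2-Addition of lithium acetylide to the enal followed by Williamson O-methylation of the lithium alkoxide in the same flask gives the propargylic, allylic methyl ether; the carbinol centre is racemic and is destroyed in step 6.

Step 5
Reactants: 13 racemic 3-methoxy-5-methylhex-4-en-1-yne
Product: 16 racemic [(3-methoxy-5-methylhex-4-en-1-yn-1-yl)oxy]tri(propan-2-yl)silane, via alkynyllithium 14 (not isolated), via lithium ynolate 15 (not isolated)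
Conditions: LiN(SiMe3)2, THF, −78 °C; t-BuOOLi (from t-BuOOH and LiN(SiMe3)2), −78 to 0 °C; TIPSOTf, −78 °C
Reagents that add atoms: tert-butyl hydroperoxide, CC(C)(C)OO; tri(propan-2-yl)silyl trifluoromethanesulfonate (TIPSOTf), CC(C)[Si](OS(=O)(=O)C(F)(F)F)(C(C)C)C(C)C
Why: The lithium acetylide attacks the peroxide oxygen to give the lithium ynolate, which the bulky silyl triflate traps on oxygen (acetylide oxidation–ynolate silylation route to siloxyalkynes); the racemic centre is untouched.

Step 6
Reactants: 8 racemic 5-methyl-2-(4-{4-[(triisopropylsilyl)oxy]phenyl}but-1-en-2-yl)hex-4-enoic acid; 16 racemic [(3-methoxy-5-methylhex-4-en-1-yn-1-yl)oxy]tri(propan-2-yl)silane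
Product: 24 triisopropyl{[2,2-dimethyl-6-(3-methylbut-2-en-1-yl)-7-(2-{4-[(triisopropylsilyl)oxy]phenyl}ethyl)-2H-chromen-5-yl]oxy}silane, via acid chloride 17 (not isolated), via vinylketene 18 (not isolated), via vinylcyclobutenone 19 (not isolated), via dienylketene 20 (not isolated), via cyclohexadienone 21 (not isolated), via phenol 22 (not isolated), via ortho-quinone methide 23 (not isolated)
Conditions: (COCl)2, DMF (cat.), CH2Cl2, 0 °C to rt, evaporate; then 16 (1.2 equiv), Et3N, toluene, rt (slow addition of 17); then 110 °C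
Reagents that add atoms: none
Why: Proposed new method: Et3N dehydrochlorinates the β,γ-unsaturated acid chloride at its doubly activated α-CH to vinylketene 18; the siloxyalkyne adds in a regioselective [2+2] (nucleophilic alkyne carbon to the ketene carbonyl carbon) to give 19 at rt, so no free ketene remains when the phenol appears; heating then causes 4π ring opening to 20, 6π closure to 21 and tautomerisation to phenol 22 (ring A), in which the ketene oxygen is the only free OH and sits ortho to the methoxyallyl arm while the alkyne oxygen is locked as the silyl ether; that OH expels methanol from the doubly activated benzylic, allylic ether to give ortho-quinone methide 23, and oxa-6π electrocyclisation closes ring B on that oxygen only; the closest known reaction types are the vinylketene–siloxyalkyne (Danheiser-type) benzannulation to resorcinol monosilyl ethers and the Dötz-type benzannulation/ortho-quinone methide/electrocyclisation route to chromenes; both racemic centres are destroyed and no new stereocentre is formed.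

Step 7
Reactants: 24 triisopropyl{[2,2-dimethyl-6-(3-methylbut-2-en-1-yl)-7-(2-{4-[(triisopropylsilyl)oxy]phenyl}ethyl)-2H-chromen-5-yl]oxy}silane
Product: 25 7-[2-(4-hydroxyphenyl)ethyl]-2,2-dimethyl-6-(3-methylbut-2-en-1-yl)-2H-chromen-5-ol
Conditions: Bu4NF, THF, 0 °C to rt; aq NH4Cl
Reagents that add atoms: none
Why: Fluoride cleaves both aryl silyl ethers (desilylation driven by Si–F bond formation) without touching the chromene, the prenyl group or the bibenzyl; the product has no stereocentre.

**Compound list**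
1 | 4-(2-bromoethyl)phenol | Oc1ccc(CCBr)cc1 | starting material
2 | [4-(2-bromoethyl)phenoxy]tri(propan-2-yl)silane | CC(C)[Si](Oc1ccc(CCBr)cc1)(C(C)C)C(C)C | intermediate
3 | diketene (4-methylideneoxetan-2-one) | C=C1CC(=O)O1 | starting material
4 | (2-{4-[(triisopropylsilyl)oxy]phenyl}ethyl)magnesium bromide | CC(C)[Si](Oc1ccc(CC[Mg]Br)cc1)(C(C)C)C(C)C | intermediate (not isolated)
5 | 3-methylidene-5-{4-[(triisopropylsilyl)oxy]phenyl}pentanoic acid | CC(C)[Si](Oc1ccc(CCC(=C)CC(=O)O)cc1)(C(C)C)C(C)C | intermediate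
6 | 1-bromo-3-methylbut-2-ene (prenyl bromide) | CC(C)=CCBr | starting material
7 | dilithium dienediolate of 5 | CC(C)[Si](Oc1ccc(CCC(=C)C=C(O[Li])O[Li])cc1)(C(C)C)C(C)C | intermediate (not isolated)
8 | racemic 5-methyl-2-(4-{4-[(triisopropylsilyl)oxy]phenyl}but-1-en-2-yl)hex-4-enoic acid | CC(C)=CCC(C(=O)O)C(=C)CCc1ccc(O[Si](C(C)C)(C(C)C)C(C)C)cc1 | intermediate
9 | acetylene | C#C | starting material
10 | 3-methylbut-2-enal (prenal) | CC(C)=CC=O | starting material
11 | lithium acetylide | [Li]C#C | intermediate (not isolated)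
12 | racemic lithium 5-methylhex-4-en-1-yn-3-olate | CC(C)=CC(O[Li])C#C | intermediate (not isolated)
13 | racemic 3-methoxy-5-methylhex-4-en-1-yne | COC(C#C)C=C(C)C | intermediate
14 | racemic (3-methoxy-5-methylhex-4-en-1-yn-1-yl)lithium | COC(C#C[Li])C=C(C)C | intermediate (not isolated)
15 | racemic lithium 3-methoxy-5-methylhex-4-en-1-yn-1-olate | COC(C#CO[Li])C=C(C)C | intermediate (not isolated)
16 | racemic [(3-methoxy-5-methylhex-4-en-1-yn-1-yl)oxy]tri(propan-2-yl)silane | COC(C#CO[Si](C(C)C)(C(C)C)C(C)C)C=C(C)C | intermediate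
17 | racemic 5-methyl-2-(4-{4-[(triisopropylsilyl)oxy]phenyl}but-1-en-2-yl)hex-4-enoyl chloride | CC(C)=CCC(C(=O)Cl)C(=C)CCc1ccc(O[Si](C(C)C)(C(C)C)C(C)C)cc1 | intermediate (not isolated)
18 | 5-methyl-2-(4-{4-[(triisopropylsilyl)oxy]phenyl}but-1-en-2-yl)hexa-1,4-dien-1-one (vinylketene) | CC(C)=CCC(=C=O)C(=C)CCc1ccc(O[Si](C(C)C)(C(C)C)C(C)C)cc1 | intermediate (not isolated)
19 | 2-(1-methoxy-3-methylbut-2-en-1-yl)-4-(3-methylbut-2-en-1-yl)-3-[(triisopropylsilyl)oxy]-4-(4-{4-[(triisopropylsilyl)oxy]phenyl}but-1-en-2-yl)cyclobut-2-en-1-one (racemic diastereomer mixture) | COC(C=C(C)C)C1=C(O[Si](C(C)C)(C(C)C)C(C)C)C(CC=C(C)C)(C(=C)CCc2ccc(O[Si](C(C)C)(C(C)C)C(C)C)cc2)C1=O | intermediate (not isolated)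
20 | racemic (3E)-2-(1-methoxy-3-methylbut-2-en-1-yl)-4-(3-methylbut-2-en-1-yl)-3-[(triisopropylsilyl)oxy]-5-(2-{4-[(triisopropylsilyl)oxy]phenyl}ethyl)hexa-1,3,5-trien-1-one (dienylketene; the 3Z isomer reverts to 19) | O=C=C(C(OC)C=C(C)C)/C(O[Si](C(C)C)(C(C)C)C(C)C)=C(/CC=C(C)C)C(=C)CCc1ccc(O[Si](C(C)C)(C(C)C)C(C)C)cc1 | intermediate (not isolated)
21 | racemic 2-(1-methoxy-3-methylbut-2-en-1-yl)-4-(3-methylbut-2-en-1-yl)-3-[(triisopropylsilyl)oxy]-5-(2-{4-[(triisopropylsilyl)oxy]phenyl}ethyl)cyclohexa-2,4-dien-1-one | COC(C=C(C)C)C1=C(O[Si](C(C)C)(C(C)C)C(C)C)C(CC=C(C)C)=C(CCc2ccc(O[Si](C(C)C)(C(C)C)C(C)C)cc2)CC1=O | intermediate (not isolated)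
22 | racemic 2-(1-methoxy-3-methylbut-2-en-1-yl)-4-(3-methylbut-2-en-1-yl)-3-[(triisopropylsilyl)oxy]-5-(2-{4-[(triisopropylsilyl)oxy]phenyl}ethyl)phenol | COC(C=C(C)C)c1c(O)cc(CCc2ccc(O[Si](C(C)C)(C(C)C)C(C)C)cc2)c(CC=C(C)C)c1O[Si](C(C)C)(C(C)C)C(C)C | intermediate (not isolated)
23 | 6-(3-methylbut-2-en-1-ylidene)-4-(3-methylbut-2-en-1-yl)-5-[(triisopropylsilyl)oxy]-3-(2-{4-[(triisopropylsilyl)oxy]phenyl}ethyl)cyclohexa-2,4-dien-1-one (dienyl arm syn to the carbonyl) | CC(C)=C/C=C1\C(=O)C=C(CCc2ccc(O[Si](C(C)C)(C(C)C)C(C)C)cc2)C(CC=C(C)C)=C1O[Si](C(C)C)(C(C)C)C(C)C | intermediate (not isolated)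
24 | triisopropyl{[2,2-dimethyl-6-(3-methylbut-2-en-1-yl)-7-(2-{4-[(triisopropylsilyl)oxy]phenyl}ethyl)-2H-chromen-5-yl]oxy}silane | CC(C)=CCc1c(CCc2ccc(O[Si](C(C)C)(C(C)C)C(C)C)cc2)cc2OC(C)(C)C=Cc2c1O[Si](C(C)C)(C(C)C)C(C)C | intermediate
25 | 7-[2-(4-hydroxyphenyl)ethyl]-2,2-dimethyl-6-(3-methylbut-2-en-1-yl)-2H-chromen-5-ol | CC(C)=CCc1c(CCc2ccc(O)cc2)cc2c(c1O)C=CC(C)(C)O2 | target

**Totals and risks**
Total step count: 7. Longest linear sequence: 5 steps (steps 1, 2, 3, 6, 7).

Step 6 is the most likely to fail. The risks are ketene dimerisation, attack of the siloxyalkyne on the acid chloride, acylation of phenol 22, or stalling before methanol is lost. The fallback sets out from 8. Acid chloride 17 is made as before but treated with Et3N at high dilution in warm toluene with no alkyne present, so that vinylketene 18 closes by 4π electrocyclisation to 2-(3-methylbut-2-en-1-yl)-3-(2-{4-[(triisopropylsilyl)oxy]phenyl}ethyl)cyclobut-2-en-1-one F1. F1 is purified and heated with 16 in toluene at 110 °C with no base or ammonium salt; thermal ring opening regenerates 18 at low steady-state concentration. The route is rejoined at 19 and so comes back at 24.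

Step 5 is second. The ynolate carries a β-methoxy group and the siloxyalkyne is acid-labile, so the oxidation may give a low yield. The fallback sets out from 10 and avoids acetylide oxidation. A Jocic–Reeve reaction (CHBr3, KOH, MeOH, 0 °C) gives racemic 2-methoxy-4-methylpent-3-enoic acid F2. MeI and K2CO3 in DMF give racemic methyl 2-methoxy-4-methylpent-3-enoate F3. Kowalski ester homologation (CH2Br2, lithium 2,2,6,6-tetramethylpiperidide, THF, −78 °C; LiN(SiMe3)2; n-BuLi, −78 °C to rt) passes through racemic lithium 1,1-dibromo-3-methoxy-5-methylhexa-1,4-dien-2-olate F4 and comes back at ynolate 15, which is silylated to 16 as in step 5.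

Step 2 is third. Without effective catalysis the Grignard reagent attacks the lactone carbonyl, and β-hydride elimination can compete. The fallback sets out from 4. Conjugate addition to ethyl buta-2,3-dienoate catalysed by CuI (THF, −40 °C, NH4Cl quench) gives ethyl 3-methylidene-5-{4-[(triisopropylsilyl)oxy]phenyl}pentanoate F5 after kinetic α-protonation. LiOH in THF/H2O at 0 °C then comes back at 5.

**Further compounds**
F1 | step 6 | 2-(3-methylbut-2-en-1-yl)-3-(2-{4-[(triisopropylsilyl)oxy]phenyl}ethyl)cyclobut-2-en-1-one | CC(C)=CCC1=C(CCc2ccc(O[Si](C(C)C)(C(C)C)C(C)C)cc2)CC1=O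
F2 | step 5 | racemic 2-methoxy-4-methylpent-3-enoic acid | COC(C=C(C)C)C(=O)O
F3 | step 5 | racemic methyl 2-methoxy-4-methylpent-3-enoate | COC(C=C(C)C)C(=O)OC
F4 | step 5 | racemic lithium 1,1-dibromo-3-methoxy-5-methylhexa-1,4-dien-2-olate | COC(C=C(C)C)C(O[Li])=C(Br)Br
F5 | step 2 | ethyl 3-methylidene-5-{4-[(triisopropylsilyl)oxy]phenyl}pentanoate | CCOC(=O)CC(=C)CCc1ccc(O[Si](C(C)C)(C(C)C)C(C)C)cc1
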